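A small charge of Z is what these flasks have: 2.20 equiv in ochre, red, amber and violet, less than the 3.3 equiv of zeta, the earlier run at 110 °C.

| setting | zeta | ochre | red | amber | violet |
|---|---|---|---|---|---|
| D | 0.18 M | 0.18 M | 0.18 M | 0.18 M | 0.18 M |
| L | 0.18 M | 0.18 M | 0.18 M | 0.18 M | 0.18 M |
| Z | 3.3 equiv | 2.20 equiv | 2.20 equiv | 2.20 equiv | 2.20 equiv |
| temperature | 110 °C | 110 °C | 85 °C | 60 °C | 35 °C |
| remark | run made earlier |  |  |  |  |
| time |  | 2.5 h | 2.5 h | 2.5 h | 2.5 h |

zeta run (percent of the D and L together charged)

| time / min | Q / % | D / % |
|---|---|---|
| 4.00 | 27 | 28 |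
| 10.0 | 43 | 24 |
| 20.0 | 51 | 24 |
| 30.0 | 55 | 23 |

(standard deviation of a reading: 1.5 percentage points)

- Z is single-handed; D and L are mirror images of each other, charged as a racemate, each of them at the stated concentration
- the earlier runs do not show what temperature does; that part of a forecast is a guess
- the handed part of Z does not stay in what it makes, so the products of the two hands are mirror images too

1. which flask leads in amount of Q, in percent of the D and L together charged ("all alike" within 1.5 percentage points) (ochre / red / amber / violet / all alike)
2. how much Q is there at the end, in percent of the D and L together charged: ochre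
3. how much Q is there at the end, in percent of the D and L together charged: red
4. how much Q is there at the end, in percent of the D and L together charged: amber
5. how much Q is there at the end, in percent of the D and L together charged: violet

We read the zeta table downward. The Q column ends at 55%, above the 50.0% of the charge that was D, so L must have been turning into D. The D column reads 24% in the second row and 23% in the last, a step inside the scatter of 1.5 percentage points. Yet Q gains 16 points over the 6.00 min between the first two rows, and less, 4 points, over the 10.0 min between the last two. With D steady, what fades must be Z, although zeta was charged with 1.65 times the D and L together.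

From the last row we keep 0.333: Q formed per Z charged, the yield on the limiting reagent. It is a reading and carries the scatter. In our own reckoning, 2.20 equiv of Z at that yield gives an estimate for Q of 36.7% of the charge. That applies to ochre, which has zeta's temperature; the table says nothing about the cooler flasks.

The forecast names ochre as the leader. It gives ochre 36.5% (32% to 42%), red 35% (27% to 40%), amber 22% (9% to 35%) and violet 5% (1% to 17%). Its grounds: “With 2.20 equiv (110% of charge), Q caps near 37%.” For the cooler flasks it states that temperature is a guess.

The leader is red at 43.7%, then ochre at 40.2%, amber at 16.1% and violet at 1.69%; red and ochre both stand above our estimate.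

    Z + D → Q (k = 0.450 M⁻¹ h⁻¹, Ea = 87.0 kJ mol⁻¹)
    Z + L → E (k = 0.0140 M⁻¹ h⁻¹, Ea = 70.0 kJ mol⁻¹)
    D ⇌ L (k = 0.0820 h⁻¹, Ea = 99.0 kJ mol⁻¹)
    Z → J (k = 7.20 × 10⁻⁴ h⁻¹, Ea = 115 kJ mol⁻¹)
    Z → G (k = 0.0470 h⁻¹, Ea = 102 kJ mol⁻¹)
    (constants at 60 °C)

Red's yield on Z is 0.397 at 2.50 h, with 6.98% of its Z left. At 0.584 h in red, Z goes to G 1.4 times as fast as to Q, so at that moment Q receives 0.418 of the Z taken by these two ways. The neighbour flask with 3.70 equiv of Z, at red's temperature and time, reaches 60.7%, a yield of 0.328.

The readings are simulated on assumed constants.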